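**Strategy.** The route rests on disconnecting the C6–C11 bond of ring A (chamigrane numbering), the bond between the spiro carbon and the quaternary CMe2 carbon, which is flanked by the C10 bromide and the C7 exocyclic methylene. This is the retron of a bromonium-initiated, allylsilane-terminated cation–olefin spirocyclisation. In one operation the key step closes ring A, joins two fully substituted carbons, relays the C10 bromide stereocentre to the spiro centre and delivers the exocyclic alkene. Its precursor is a monocyclic (E)-tetrasubstituted allylsilane on a 4-methylcyclohexene (ring B) that carries an enantioenriched vicinal bromochloride chain. The ring B halogens follow by substrate control.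

Key step: step 10

Remark: chamigrane numbering is used for the spirocycles: ring B is C1–C5 plus C6, ring A is C6–C11, C7 bears the exocyclic C14H2, C10 the bromine and C11 the two methyl groups.
Assumption: in step 1 the enantiomer of the Schiff-base ligand is taken that delivers the (S)-bromide.

**Step 1**
Reactants: 1 3-methylbut-2-en-1-ol (prenol)
Product: 2 (2S)-2-bromo-3-chloro-3-methylbutan-1-ol
Conditions: NBS, ClTi(OiPr)3, chiral tridentate Schiff-base ligand (20 mol %), hexanes, −20 °C
Reagents that add atoms: N-bromosuccinimide O=C1CCC(=O)N1Br; chlorotitanium triisopropoxide CC(C)O[Ti](Cl)(OC(C)C)OC(C)C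
Why: Titanium-alkoxide-directed catalytic enantioselective bromochlorination of an allylic alcohol, in which the ligand-bound titanium alkoxide fixes the face that receives Br+ and the titanium-bound chloride opens the bromonium anti at the tertiary carbon, should set the (S)-C–Br centre that becomes C10.

**Step 2**
Reactants: 2 (2S)-2-bromo-3-chloro-3-methylbutan-1-ol
Product: 3 (2S)-2-bromo-3-chloro-3-methylbutyl trifluoromethanesulfonate
Conditions: Tf2O, 2,6-lutidine, CH2Cl2, −78 °C
Reagents that add atoms: trifluoromethanesulfonic anhydride O=S(=O)(OS(=O)(=O)C(F)(F)F)C(F)(F)F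
Why: O-sulfonylation of the primary alcohol should give a triflate whose ionisation is retarded by the β-bromine, and no stereocentre is touched.

**Step 3**
Reactants: 3 (2S)-2-bromo-3-chloro-3-methylbutyl trifluoromethanesulfonate; 4 ethyl 2-acetylpent-4-enoate (ethyl 2-allylacetoacetate, racemic)
Product: 6 ethyl (6S)-6-bromo-7-chloro-7-methyl-3-oxo-2-(prop-2-en-1-yl)octanoate, via dilithium 1,3-dianion 5 (not isolated)
Conditions: 4, LiN(iPr)2 (2.1 equiv), THF, 0 °C; then 3, −78 → −40 °C; 1 M HCl
Reagents that add atoms: none
Why: γ-Alkylation of an acetoacetate 1,3-dianion, in which the more basic terminal carbanion displaces the primary triflate by SN2 far faster than it attacks the secondary bromide or tertiary chloride, should leave the bromide stereocentre intact and give C2 as an inconsequential epimer mixture.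

**Step 4**
Reactants: 6 ethyl (6S)-6-bromo-7-chloro-7-methyl-3-oxo-2-(prop-2-en-1-yl)octanoate
Product: 7 ethyl (2Z,6S)-6-bromo-7-chloro-7-methyl-2-(prop-2-en-1-yl)-3-{[(trifluoromethyl)sulfonyl]oxy}oct-2-enoate
Conditions: LiOSO2CF3, Et3N, Tf2O, CH2Cl2, 0 °C
Reagents that add atoms: trifluoromethanesulfonic anhydride O=S(=O)(OS(=O)(=O)C(F)(F)F)C(F)(F)F
Why: Stereoselective enol triflation of a β-keto ester through the lithium-chelated enolate should place OTf cis to CO2Et, which fixes the geometry of the later tetrasubstituted alkene.

**Step 5**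
Reactants: 7 ethyl (2Z,6S)-6-bromo-7-chloro-7-methyl-2-(prop-2-en-1-yl)-3-{[(trifluoromethyl)sulfonyl]oxy}oct-2-enoate
Product: 8 (2Z,6S)-6-bromo-7-chloro-1-hydroxy-7-methyl-2-(prop-2-en-1-yl)oct-2-en-3-yl trifluoromethanesulfonate
Conditions: iBu2AlH (2.2 equiv), CH2Cl2, −78 °C; aq. KNaC4H4O6
Reagents that add atoms: none
Why: 1,2-Reduction of the conjugated ester by the aluminium hydride should give the allylic alcohol with retention of alkene geometry, the enol triflate and the alkyl halides being inert at −78 °C.

**Step 6**
Reactants: 8 (2Z,6S)-6-bromo-7-chloro-1-hydroxy-7-methyl-2-(prop-2-en-1-yl)oct-2-en-3-yl trifluoromethanesulfonate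
Product: 9 (2Z,6S)-1,6-dibromo-7-chloro-7-methyl-2-(prop-2-en-1-yl)oct-2-en-3-yl trifluoromethanesulfonate
Conditions: CBr4, PPh3, CH2Cl2, 0 °C
Reagents that add atoms: tetrabromomethane BrC(Br)(Br)Br
Why: Appel bromination of the primary allylic alcohol under neutral conditions should proceed by SN2 without allylic transposition, because the SN2' carbon is fully substituted.

**Step 7**
Reactants: 9 (2Z,6S)-1,6-dibromo-7-chloro-7-methyl-2-(prop-2-en-1-yl)oct-2-en-3-yl trifluoromethanesulfonate
Product: 10 (5E,9S)-9-bromo-10-chloro-2,10-dimethyl-5-(prop-2-en-1-yl)undeca-1,5-dien-6-yl trifluoromethanesulfonate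
Conditions: 2-methylallylmagnesium chloride (1.1 equiv), THF, −78 → −30 °C
Reagents that add atoms: 2-methylallylmagnesium chloride CC(=C)C[Mg]Cl
Why: Allyl–allyl coupling by SN2 displacement of the primary allylic bromide with the symmetric 2-methylallyl Grignard reagent should install the second ring B arm, SN2' attack being blocked at the fully substituted triflate-bearing carbon.

**Step 8**
Reactants: 10 (5E,9S)-9-bromo-10-chloro-2,10-dimethyl-5-(prop-2-en-1-yl)undeca-1,5-dien-6-yl trifluoromethanesulfonate
Product: 11 (1E,4S)-4-bromo-5-chloro-5-methyl-1-(4-methylcyclohex-3-en-1-ylidene)hexyl trifluoromethanesulfonate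
Conditions: (H2IMes)(PCy3)Cl2Ru=CHPh (second-generation Grubbs catalyst, 3 mol %), CH2Cl2, 40 °C
Reagents that add atoms: none
Why: Ring-closing olefin metathesis between the monosubstituted and the 1,1-disubstituted alkene should close ring B as a trisubstituted cyclohexene, while the inert tetrasubstituted enol triflate keeps its geometry (triflate trans to the CH2–CH= arm).

**Step 9**
Reactants: 11 (1E,4S)-4-bromo-5-chloro-5-methyl-1-(4-methylcyclohex-3-en-1-ylidene)hexyl trifluoromethanesulfonate
Product: 12 [(2E,5S)-5-bromo-6-chloro-6-methyl-2-(4-methylcyclohex-3-en-1-ylidene)heptyl]trimethylsilane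
Conditions: Me3SiCH2MgCl, Pd(PPh3)4 (5 mol %), Et2O, 0 °C → rt
Reagents that add atoms: (trimethylsilyl)methylmagnesium chloride C[Si](C)(C)C[Mg]Cl
Why: Kumada cross-coupling of the enol triflate under zerovalent palladium catalysis should give the tetrasubstituted allylsilane with retention of geometry, oxidative addition into the vinyl triflate being much faster than into the secondary alkyl bromide.

**Step 10**
Reactants: 12 [(2E,5S)-5-bromo-6-chloro-6-methyl-2-(4-methylcyclohex-3-en-1-ylidene)heptyl]trimethylsilane
Product: 14 (6S,10S)-10-bromochamigra-2,7(14)-diene [(6S,10S)-10-bromo-β-chamigrene], via bromonium chloride 13 (not isolated)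
Conditions: (CF3)2CHOH (0.01 M), 2,6-di-tert-butyl-4-methylpyridine, 0 °C → rt
Reagents that add atoms: none
Why: The fluorinated alcohol ionises the tertiary C–Cl bond with anchimeric assistance of the neighbouring bromine, so the enantiopure bromonium ion 13 forms regiospecifically without external electrophilic bromine; the ring carbon (γ-carbon) of the allylsilane then attacks the dimethyl-substituted carbon anti to bromine and the β-silyl cation loses Me3Si+ to chloride, leaving the C7 exocyclic methylene. The closest known reaction types are the stereospecific bromopolyene cyclisation triggered by solvolysis of an enantioenriched vicinal bromochloride and the allylsilane-terminated cation–olefin cyclisation. Ring A closes in a 6-endo-trig mode with respect to the allylsilane alkene, by forming the C6–C11 bond between two fully substituted carbons. C10 keeps its (S) configuration because its C–Br bond is never broken, and it sets the new spiro centre C6 through a chair transition state with equatorial bromine, in which the alkene substituent cis to the tether (the CH2–CH= arm) becomes axial on ring A, so the (E)-allylsilane should give (6S). The step needs chemoselectivity for the allylsilane over the ring B alkene (secured by the six-membered transition state), regioselective alkene formation (secured by silicon, which excludes the endocyclic isomer) and suppression of E1 loss and protodesilylation (hindered pyridine buffer, high dilution).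

**Step 11**
Reactants: 14 (6S,10S)-10-bromochamigra-2,7(14)-diene
Product: 15 (2S,3R,6S,10S)-10-bromo-2,3-epoxychamigr-7(14)-ene
Conditions: mCPBA (1.05 equiv), NaHCO3, CH2Cl2, 0 °C
Reagents that add atoms: 3-chloroperoxybenzoic acid OOC(=O)c1cccc(Cl)c1
Why: Prilezhaev epoxidation should take place at the electron-rich trisubstituted ring B alkene rather than the hindered exocyclic alkene, and on the face anti to the axial C7 substituent of the spiro centre (the C11 side), which sets the (2S,3R)-epoxide.

**Step 12**
Reactants: 15 (2S,3R,6S,10S)-10-bromo-2,3-epoxychamigr-7(14)-ene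
Product: 16 (2R,3R,6S,10S)-10-bromo-2-chlorochamigr-7(14)-en-3-ol
Conditions: LiCl, AcOH, THF, rt
Reagents that add atoms: lithium chloride [Li+].[Cl-]
Why: Acid-assisted SN2 opening of the epoxide by chloride at the less substituted C2 with inversion, which is also the trans-diaxial opening mode of the half-chair with C11 equatorial, should set (2R)-Cl trans to the C3 hydroxyl.

**Step 13**
Reactants: 16 (2R,3R,6S,10S)-10-bromo-2-chlorochamigr-7(14)-en-3-ol
Product: 17 (2R,3R,6S,10S)-3,10-dibromo-2-chlorochamigr-7(14)-ene (target)
Conditions: Me2C=C(Br)NMe2 (1.5 equiv), CH2Cl2, 0 °C → rt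
Reagents that add atoms: 1-bromo-N,N,2-trimethylprop-1-en-1-amine CC(C)=C(Br)N(C)C
Why: Neutral deoxybromination of the tertiary alcohol with an α-bromoenamine (alkoxyiminium bromide, then SN1-type substitution) should proceed with net retention, because the antiperiplanar axial C2 chlorine assists ionisation and bromide re-enters on the face the oxygen left, giving the trans-diaxial (3R)-bromide without free HBr that would attack the exocyclic alkene.

**Compound list**
1 | 3-methylbut-2-en-1-ol (prenol) | CC(C)=CCO | starting material
2 | (2S)-2-bromo-3-chloro-3-methylbutan-1-ol | OC[C@H](Br)C(C)(C)Cl | intermediate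
3 | (2S)-2-bromo-3-chloro-3-methylbutyl trifluoromethanesulfonate | FC(F)(F)S(=O)(=O)OC[C@H](Br)C(C)(C)Cl | intermediate
4 | ethyl 2-acetylpent-4-enoate (ethyl 2-allylacetoacetate, racemic) | CCOC(=O)C(CC=C)C(C)=O | starting material
5 | dilithium 1,3-dianion of 4 (not isolated) | [Li+].[Li+].CCOC(=O)[C-](CC=C)C(=O)[CH2-] | intermediate
6 | ethyl (6S)-6-bromo-7-chloro-7-methyl-3-oxo-2-(prop-2-en-1-yl)octanoate (C2 epimers) | CCOC(=O)C(CC=C)C(=O)CC[C@H](Br)C(C)(C)Cl | intermediate
7 | ethyl (2Z,6S)-6-bromo-7-chloro-7-methyl-2-(prop-2-en-1-yl)-3-{[(trifluoromethyl)sulfonyl]oxy}oct-2-enoate | CCOC(=O)/C(CC=C)=C(\OS(=O)(=O)C(F)(F)F)CC[C@H](Br)C(C)(C)Cl | intermediate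
8 | (2Z,6S)-6-bromo-7-chloro-1-hydroxy-7-methyl-2-(prop-2-en-1-yl)oct-2-en-3-yl trifluoromethanesulfonate | OC/C(CC=C)=C(\OS(=O)(=O)C(F)(F)F)CC[C@H](Br)C(C)(C)Cl | intermediate
9 | (2Z,6S)-1,6-dibromo-7-chloro-7-methyl-2-(prop-2-en-1-yl)oct-2-en-3-yl trifluoromethanesulfonate | BrC/C(CC=C)=C(\OS(=O)(=O)C(F)(F)F)CC[C@H](Br)C(C)(C)Cl | intermediate
10 | (5E,9S)-9-bromo-10-chloro-2,10-dimethyl-5-(prop-2-en-1-yl)undeca-1,5-dien-6-yl trifluoromethanesulfonate | C=C(C)CC/C(CC=C)=C(\OS(=O)(=O)C(F)(F)F)CC[C@H](Br)C(C)(C)Cl | intermediate
11 | (1E,4S)-4-bromo-5-chloro-5-methyl-1-(4-methylcyclohex-3-en-1-ylidene)hexyl trifluoromethanesulfonate | CC1=CC/C(CC1)=C(/OS(=O)(=O)C(F)(F)F)CC[C@H](Br)C(C)(C)Cl | intermediate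
12 | [(2E,5S)-5-bromo-6-chloro-6-methyl-2-(4-methylcyclohex-3-en-1-ylidene)heptyl]trimethylsilane | CC1=CC/C(CC1)=C(/C[Si](C)(C)C)CC[C@H](Br)C(C)(C)Cl | intermediate
13 | bromonium chloride formed from 12 by loss of chloride (not isolated) | CC1=CC/C(CC1)=C(/C[Si](C)(C)C)CC[C@@H]1[Br+]C1(C)C.[Cl-] | intermediate
14 | (6S,10S)-10-bromochamigra-2,7(14)-diene [(6S,10S)-10-bromo-β-chamigrene] | C=C1CC[C@H](Br)C(C)(C)[C@]12CCC(C)=CC2 | intermediate
15 | (2S,3R,6S,10S)-10-bromo-2,3-epoxychamigr-7(14)-ene | C=C1CC[C@H](Br)C(C)(C)[C@]12CC[C@@]3(C)O[C@H]3C2 | intermediate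
16 | (2R,3R,6S,10S)-10-bromo-2-chlorochamigr-7(14)-en-3-ol | C=C1CC[C@H](Br)C(C)(C)[C@]12CC[C@@](C)(O)[C@H](Cl)C2 | intermediate
17 | (2R,3R,6S,10S)-3,10-dibromo-2-chlorochamigr-7(14)-ene | C=C1CC[C@H](Br)C(C)(C)[C@]12CC[C@@](C)(Br)[C@H](Cl)C2 | target

**Total step count:** 13 steps. **Longest linear sequence:** 13 steps (from 1).

**Steps most likely to fail**

1. Step 13 (tertiary alcohol to tertiary bromide). Ionisation of the β-chloro tertiary centre may end in E1 elimination or halogen migration, and any acid formed may add to or isomerise the C7 exocyclic alkene. The fallback sets out from 11 and comes back at 17; it installs the ring B halogens before the acid-sensitive allylsilane and exocyclic alkene exist. Shi epoxidation of the ring B alkene of 11 (fructose-derived ketone of the required enantiomeric series, KHSO5, buffered MeCN/H2O; the enol triflate alkene is too electron-poor to react) should give the epoxide F1. LiCl/AcOH should open it at the secondary carbon to the trans-chlorohydrin F2. Aqueous HBr with LiBr should then convert the tertiary alcohol, with chlorine participation, into the trans-bromochloride F3, the only alkene present being the acid-stable enol triflate. Kumada coupling as in step 9 should give the allylsilane F4, and solvolysis as in step 10 should close ring A and give 17 directly. Attack on ring B would occur equatorially, anti to the axial C2 chlorine, which matches the chair demanded by the (E)-allylsilane and the (S)-bromide.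

2. Step 10 (key spirocyclisation). The tetrasubstituted allylsilane may be protodesilylated, or the tertiary cation may lose a proton, before the C6–C11 bond forms. The fallback sets out from 11 and comes back at 14; it replaces silicon-directed termination by proton loss. Negishi methylation of 11 (MeZnCl, Pd(PPh3)4, THF) should give the methyl-terminated bromochloride F5, which has no acid-labile C–Si bond. Its solvolysis in (CF3)2CHOH should give 14 by loss of a C14 proton, together with the endocyclic alkene isomer, to be separated on AgNO3-impregnated silica.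

3. Step 3 (dianion alkylation). The strongly basic dianion may cause E2 loss of triflic acid or halophilic attack on the vicinal dihalide instead of SN2 at the β-branched primary carbon. The fallback sets out from 3 and comes back at 6; it uses a soft nucleophile and builds the keto ester by acylation. Sodium di-tert-butyl malonate should displace the triflate to give the malonate F6. Acid-mediated loss of both tert-butyl groups with decarboxylation (TsOH, toluene, 80 °C) should give the acid F7. Carbonyldiimidazole should convert it into the acyl imidazolide F8. Claisen-type C-acylation of the lithium enolate of ethyl pent-4-enoate F9 (LiN(iPr)2, THF, −78 °C, 2 equiv) with F8 should give 6.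

**Further compounds**
F1 | step 13 | (1E,4S)-4-bromo-5-chloro-5-methyl-1-[(1S,6R)-6-methyl-7-oxabicyclo[4.1.0]heptan-3-ylidene]hexyl trifluoromethanesulfonate | FC(F)(F)S(=O)(=O)O/C(CC[C@H](Br)C(C)(C)Cl)=C1\CC[C@@]2(C)O[C@H]2C1
F2 | step 13 | (1E,4S)-4-bromo-5-chloro-1-[(3R,4R)-3-chloro-4-hydroxy-4-methylcyclohexylidene]-5-methylhexyl trifluoromethanesulfonate | FC(F)(F)S(=O)(=O)O/C(CC[C@H](Br)C(C)(C)Cl)=C1\CC[C@@](C)(O)[C@H](Cl)C1
F3 | step 13 | (1E,4S)-4-bromo-1-[(3R,4R)-4-bromo-3-chloro-4-methylcyclohexylidene]-5-chloro-5-methylhexyl trifluoromethanesulfonate | FC(F)(F)S(=O)(=O)O/C(CC[C@H](Br)C(C)(C)Cl)=C1\CC[C@@](C)(Br)[C@H](Cl)C1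
F4 | step 13 | [(2E,5S)-5-bromo-2-[(3R,4R)-4-bromo-3-chloro-4-methylcyclohexylidene]-6-chloro-6-methylheptyl]trimethylsilane | C[Si](C)(C)C/C(CC[C@H](Br)C(C)(C)Cl)=C1\CC[C@@](C)(Br)[C@H](Cl)C1
F5 | step 10 | 4-[(2Z,5S)-5-bromo-6-chloro-6-methylheptan-2-ylidene]-1-methylcyclohex-1-ene | CC1=CC/C(CC1)=C(/C)CC[C@H](Br)C(C)(C)Cl
F6 | step 3 | di-tert-butyl 2-[(2S)-2-bromo-3-chloro-3-methylbutyl]propanedioate | CC(C)(C)OC(=O)C(C[C@H](Br)C(C)(C)Cl)C(=O)OC(C)(C)C
F7 | step 3 | (4S)-4-bromo-5-chloro-5-methylhexanoic acid | OC(=O)CC[C@H](Br)C(C)(C)Cl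
F8 | step 3 | (4S)-4-bromo-5-chloro-1-(1H-imidazol-1-yl)-5-methylhexan-1-one | O=C(CC[C@H](Br)C(C)(C)Cl)n1ccnc1
F9 | step 3 | lithium enolate of ethyl pent-4-enoate | [Li+].CCOC([O-])=CCC=C
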